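Readings and results were generated by integration with constants of no real substance, and the scatter is random.

0.0288 min⁻¹ is the tail constant: the net first-order constant at which L falls once its loss has overtaken its making, as read from the last two green readings.

| setting | grey | green | flask |
|---|---|---|---|
| G | 0.30 M | 0.20 M | 0.30 M |
| X | 11 mM (held) | 11 mM (held) | 11 mM (held) |
| remark | the very flask that is asked about, followed so far | run made earlier |  |
| time |  |  | 50 min |

- grey (time / min: L / %): 5.00: 16.9; 10.0: 15.9; 15.0: 13.7; 20.0: 11.9; 25.0: 8.3
- green (time / min: L / %): 3.00: 14.9; 5.00: 17.0; 10.0: 16.2; 20.0: 10.5; 40.0: 5.9

(scatter of a reading: 0.5 percentage points)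

* at 50 min, what has stopped the reaction, if anything has (all of G has reacted / forward and back rates have come level / it is still moving)
* L at 50 min, in percent of the G charged

- at the start none of X is in solution
- the reaction counts as stopped when no species that holds the G changes by six tenths of a point or more over the second half of the time

In percent of the G charged, the grey and green runs stand level at 5.00 min, with 16.9% against 17.0%, so we carry the constant from the green run to the grey flask. Our own reckoning starts from the last grey reading, 8.3% at 25.0 min, and decays it at the tail constant to 50 min, which gives 4.04%. That is a drop of 4.3 percentage points over the second half of the time, more than the scatter of 0.5 points and outside the stopping margin given above, so we expect the grey flask to be still moving. The forecast's answers are "it is still moving" and L at 4.2%, holding that “the green run can stand in for the later part of the grey flask”. The simulation of the grey flask answers "it is still moving" and gives L at 3.17%, which is 0.87 points below our reckoning.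

    Z + L → E (k = 17.0 M⁻¹ min⁻¹)
    Z ⇌ Q (K = 8.10, k = 1.80 min⁻¹)
    X ⇌ Z, rate k3*(csat - [Z]) (kL = 51.0 min⁻¹)
    G + Z ⇌ L (K = 51.0 M⁻¹, k = 8.50 M⁻¹ min⁻¹)

A neighbouring flask has the same charge but is read at 30 min. The tail constant, applied to the last grey reading over the 5.00 min from that reading to 30 min, gives 7.19%. The neighbouring flask holds 7.42% of L.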